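The upper flavan is cut at two bonds at once: C2–C3 of its ring C and the C4–C8 interflavan bond. A racemic O-aryl methyl acetal of the ring-B aldehyde, carrying a (Z)-2-acetoxyvinyl group ortho on ring A, is ionised by a chiral confined acid. The aryl oxocarbenium (C2, between O1 and ring B) is attacked by enol-acetate carbon C3 in a Prins-type closure that sets C2 and C3 cis; the charge arrives at C4, a benzylic position stabilised by O1 and the 5,7-dioxygenated ring A, where C8 of tetra-O-benzyl-(+)-taxifolin adds trans to the 3-acetoxy group. Ring C, three stereocentres and the union of both halves arise in one operation.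

Key step: step 7

Remark: the hand of the chiral acid that gives the 2R,3R series cannot be predicted with certainty and is assigned by a pilot run. Compounds 1, 3 and 9 are taken as commercial.

Step 1
Reactants: 1 3,5-bis(benzyloxy)phenol
Product: 2 2,4-bis(benzyloxy)-6-hydroxybenzaldehyde
Conditions: MgCl2, Et3N, (CH2O)n, MeCN, reflux; aq. HCl work-up
Reagents that add atoms: formaldehyde (from paraformaldehyde), C=O
Why: Magnesium-mediated ortho-formylation (Casnati–Skattebøl) delivers formaldehyde only ortho to the phenoxide oxygen, and the two ortho positions of 1 are equivalent.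

Step 2
Reactants: 3 3,4-bis(benzyloxy)benzaldehyde
Product: 4 3,4-bis(benzyloxy)benzaldehyde dimethyl acetal
Conditions: HC(OMe)3, p-TsOH·H2O (cat.), MeOH, rt; Et3N quench
Reagents that add atoms: trimethyl orthoformate, COC(OC)OC
Why: Acid-catalysed acetalisation, with the orthoformate as dehydrating methoxy donor, should drive the aldehyde fully to the dimethyl acetal.

Step 3
Reactants: 4 3,4-bis(benzyloxy)benzaldehyde dimethyl acetal, 2 2,4-bis(benzyloxy)-6-hydroxybenzaldehyde
Product: 6 2,4-bis(benzyloxy)-6-{[3,4-bis(benzyloxy)phenyl](methoxy)methoxy}benzaldehyde (racemic mixed acetal), via α-chloro ether 5 (not isolated)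
Conditions: 4, AcCl (1.05 equiv), ZnBr2 (0.5 mol%), CH2Cl2, 0 °C to rt; then 2, i-Pr2NEt, 0 °C; aq. NaHCO3 work-up, Et3N-deactivated silica
Reagents that add atoms: none
Why: Acetal–acyl chloride exchange gives the α-chloro ether, which alkylates the phenoxide of 2 in an SN1-type Williamson etherification (the standard way to aryl methyl acetals of benzaldehydes); the acetal centre is racemic and is erased again in step 7.

Step 4
Reactants: 6 racemic mixed acetal aldehyde
Product: 7 1,5-bis(benzyloxy)-3-{[3,4-bis(benzyloxy)phenyl](methoxy)methoxy}-2-ethynylbenzene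
Conditions: Me3SiCHN2, n-BuLi, THF, −78 °C; then 6, −78 °C to rt
Reagents that add atoms: trimethylsilyldiazomethane, C[Si](C)(C)C=[N+]=[N-]
Why: Colvin rearrangement (addition of lithiated trimethylsilyldiazomethane, Peterson-type elimination, loss of N2 and 1,2-hydrogen shift of the alkylidene carbene) homologates the aldehyde to the terminal alkyne under aprotic basic conditions that should spare the labile mixed acetal.

Step 5
Reactants: 7 aryl alkyne
Product: 8 (Z)-2-{2,4-bis(benzyloxy)-6-{[3,4-bis(benzyloxy)phenyl](methoxy)methoxy}phenyl}ethenyl acetate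
Conditions: AcOH (1.3 equiv), [RuCl2(p-cymene)]2 (1 mol%), P(4-ClC6H4)3 (3 mol%), DMAP (4 mol%), toluene, 60 °C
Reagents that add atoms: acetic acid, CC(=O)O
Why: Ruthenium-catalysed anti-Markovnikov addition of a carboxylic acid to a terminal alkyne proceeds through a ruthenium vinylidene and gives the (Z)-enol ester, while DMAP buffers the acid so that the acetal should survive.

Step 6
Reactants: 9 (2R,3R)-(+)-taxifolin
Product: 10 (2R,3R)-5,7,3',4'-tetra-O-benzyltaxifolin
Conditions: BnBr (4.5 equiv), K2CO3, DMF, rt, Ar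
Reagents that add atoms: benzyl bromide, BrCc1ccccc1
Why: Williamson O-benzylation of the four phenols (K2CO3 does not deprotonate the aliphatic 3-OH) should leave both stereocentres untouched and leave C8, flanked by O1 and one benzyloxy group, as the most accessible nucleophilic ring carbon.

Step 7
Reactants: 8 (Z)-enol acetate mixed acetal, 10 (2R,3R)-5,7,3',4'-tetra-O-benzyltaxifolin
Product: 13 octa-O-benzyl 3-O-acetyl-epicatechin-(4β→8)-taxifolin (upper half 2R,3R,4R; lower half 2R,3R), via aryl oxocarbenium ion 11 (not isolated), via flavan-4-yl cation 12 (not isolated)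
Conditions: imidodiphosphorimidate acid [(3,3'-bis(3,5-(CF3)2C6H3)-1,1'-binaphthyl-2,2'-diyl-O,O')P(=NSO2CF3)]2NH (5 mol%, of the enantiomeric series that gives the 2R,3R upper half), 10 (3 equiv), 5 Å MS, CH2Cl2, −60 to −30 °C, slow addition of 8; Et3N quench
Reagents that add atoms: none
Why: Proposed new method: the chiral acid protonates the methoxy group of racemic 8 and both acetal epimers collapse to the same planar (E)-aryl oxocarbenium ion 11 paired with the chiral anion, whose C2 is attacked by the acetoxy-bearing alkene carbon C3 to give benzylic cation 12, which C8 of 10 then captures in a Friedel–Crafts alkylation. The closest known reactions are the Prins/Friedel–Crafts cascade of acetal-derived oxocarbenium ions, confined-acid-catalysed asymmetric Prins cyclisations and the arylation of flavan-4-yl cations used for 4→8 proanthocyanidin bonds; new here are the O-aryl oxocarbenium ion, the enol ester as π-nucleophile and the control of both events by one chiral anion. Ring C closes in a 6-endo Prins mode (the C=O+ and the C=C bond both end up in the ring) through a half-chair in which only C2 leaves the plane of ring A. C2 and C3 should become cis because the (E)-oxocarbenium places ring B pseudo-equatorial and the (Z)-enol acetate places the acetoxy group pseudo-axial; their absolute configuration (2R,3R) is set by the chiral counteranion, and C4 (R) is set by the axial 3-acetoxy group, which shields one face (acetoxonium participation) so that 10 adds trans to it. The step needs attack through C3 and not C4, which the three oxygens of ring A secure by making C4 the cation-stabilising terminus while acetoxy is only a weak donor; it also needs capture by C8 of 10 and not by C6 or by ring A of a second upper half, which the excess of 10, the slow addition of 8 and the lower steric demand at C8 are meant to secure. Because 10 is enantiopure, any upper half of the wrong hand ends up in a diastereomer of 13 that chromatography can remove.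

Step 8
Reactants: 13 acetylated octabenzyl dimer
Product: 14 octa-O-benzyl epicatechin-(4β→8)-taxifolin (upper half 2R,3R,4R; lower half 2R,3R)
Conditions: K2CO3 (cat.), MeOH/THF, 0 °C, Ar
Reagents that add atoms: none
Why: Mild base-catalysed transesterification (Zemplén-type methanolysis) removes the secondary acetate, and the low temperature and short contact time are chosen to avoid enolisation of the α-hydroxy ketone of the lower half.

Step 9
Reactants: 14 octabenzyl dimer
Product: 15 epicatechin-(4β→8)-taxifolin (target, CNP0210692.1)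
Conditions: H2 (1 atm), Pd(OH)2/C, THF/MeOH/H2O, rt
Reagents that add atoms: none
Why: Catalytic hydrogenolysis cleaves the eight benzyl ethers under neutral conditions that should leave the cyclic benzylic ethers of both C rings, the aryl ketone and the interflavan bond intact.

Compound list
1 | 3,5-bis(benzyloxy)phenol | Oc1cc(OCc2ccccc2)cc(OCc2ccccc2)c1 | starting material
2 | 2,4-bis(benzyloxy)-6-hydroxybenzaldehyde | O=Cc1c(O)cc(OCc2ccccc2)cc1OCc1ccccc1 | intermediate
3 | 3,4-bis(benzyloxy)benzaldehyde | O=Cc1ccc(OCc2ccccc2)c(OCc2ccccc2)c1 | starting material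
4 | 3,4-bis(benzyloxy)benzaldehyde dimethyl acetal | COC(OC)c1ccc(OCc2ccccc2)c(OCc2ccccc2)c1 | intermediate
5 | 1,2-bis(benzyloxy)-4-[chloro(methoxy)methyl]benzene (racemic, not isolated) | COC(Cl)c1ccc(OCc2ccccc2)c(OCc2ccccc2)c1 | intermediate
6 | 2,4-bis(benzyloxy)-6-{[3,4-bis(benzyloxy)phenyl](methoxy)methoxy}benzaldehyde (racemic at the acetal carbon) | O=Cc1c(OC(OC)c2ccc(OCc3ccccc3)c(OCc3ccccc3)c2)cc(OCc2ccccc2)cc1OCc1ccccc1 | intermediate
7 | 1,5-bis(benzyloxy)-3-{[3,4-bis(benzyloxy)phenyl](methoxy)methoxy}-2-ethynylbenzene (racemic) | C#Cc1c(OC(OC)c2ccc(OCc3ccccc3)c(OCc3ccccc3)c2)cc(OCc2ccccc2)cc1OCc1ccccc1 | intermediate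
8 | (Z)-2-{2,4-bis(benzyloxy)-6-{[3,4-bis(benzyloxy)phenyl](methoxy)methoxy}phenyl}ethenyl acetate (racemic at the acetal carbon) | CC(=O)O/C=C\c1c(OC(OC)c2ccc(OCc3ccccc3)c(OCc3ccccc3)c2)cc(OCc2ccccc2)cc1OCc1ccccc1 | intermediate
9 | (2R,3R)-(+)-taxifolin | O=C1c2c(O)cc(O)cc2O[C@H](c2ccc(O)c(O)c2)[C@H]1O | starting material
10 | (2R,3R)-5,7,3',4'-tetra-O-benzyltaxifolin | O=C1c2c(OCc3ccccc3)cc(OCc3ccccc3)cc2O[C@H](c2ccc(OCc3ccccc3)c(OCc3ccccc3)c2)[C@H]1O | intermediate
11 | aryl oxocarbenium ion from 8 (cation drawn without its counteranion, not isolated) | CC(=O)O/C=C\c1c([O+]=Cc2ccc(OCc3ccccc3)c(OCc3ccccc3)c2)cc(OCc2ccccc2)cc1OCc1ccccc1 | intermediate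
12 | (2R,3R)-3-acetoxy-5,7-bis(benzyloxy)-2-[3,4-bis(benzyloxy)phenyl]chroman-4-ylium (cation drawn without its counteranion, not isolated) | [CH+]1c2c(OCc3ccccc3)cc(OCc3ccccc3)cc2O[C@H](c2ccc(OCc3ccccc3)c(OCc3ccccc3)c2)[C@@H]1OC(C)=O | intermediate
13 | (2R,3R)-8-{(2R,3R,4R)-3-acetoxy-5,7-bis(benzyloxy)-2-[3,4-bis(benzyloxy)phenyl]chroman-4-yl}-5,7-bis(benzyloxy)-2-[3,4-bis(benzyloxy)phenyl]-3-hydroxychroman-4-one | O=C1c2c(OCc5ccccc5)cc(OCc5ccccc5)c([C@H]3c4c(OCc5ccccc5)cc(OCc5ccccc5)cc4O[C@H](c4ccc(OCc5ccccc5)c(OCc5ccccc5)c4)[C@@H]3OC(C)=O)c2O[C@H](c2ccc(OCc3ccccc3)c(OCc3ccccc3)c2)[C@H]1O | intermediate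
14 | (2R,3R)-8-{(2R,3R,4R)-5,7-bis(benzyloxy)-2-[3,4-bis(benzyloxy)phenyl]-3-hydroxychroman-4-yl}-5,7-bis(benzyloxy)-2-[3,4-bis(benzyloxy)phenyl]-3-hydroxychroman-4-one | O=C1c2c(OCc5ccccc5)cc(OCc5ccccc5)c([C@H]3c4c(OCc5ccccc5)cc(OCc5ccccc5)cc4O[C@H](c4ccc(OCc5ccccc5)c(OCc5ccccc5)c4)[C@@H]3O)c2O[C@H](c2ccc(OCc3ccccc3)c(OCc3ccccc3)c2)[C@H]1O | intermediate
15 | epicatechin-(4β→8)-taxifolin, (2R,3R)-2-(3,4-dihydroxyphenyl)-8-[(2R,3R,4R)-2-(3,4-dihydroxyphenyl)-3,5,7-trihydroxychroman-4-yl]-3,5,7-trihydroxychroman-4-one | O=C1c2c(O)cc(O)c([C@H]3c4c(O)cc(O)cc4O[C@H](c4ccc(O)c(O)c4)[C@@H]3O)c2O[C@H](c2ccc(O)c(O)c2)[C@H]1O | target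

Total step count: 9. Longest linear sequence: 7 steps (steps 1, 3, 4, 5, 7, 8, 9 from compound 1; equally steps 2, 3, 4, 5, 7, 8, 9 from compound 3).

Steps most likely to fail

Step 7. Three processes may go wrong: poor enantiofacial control in the C2–C3 bond formation; closure through C4 instead of C3 (five-ring formation) or direct protonation of the electron-rich styrene; and capture of the C4 cation by ring A of a second upper half instead of by the less nucleophilic ring of 10 (oligomerisation). The fallback uses the established C4 activation of a preformed flavan-3-ol, sets out from 10 and returns at 14. Commercial (−)-epicatechin would be benzylated on its four phenols (BnBr, K2CO3, DMF) to 5,7,3',4'-tetra-O-benzyl-(−)-epicatechin F1. F1 would be oxidised at C4 with DDQ in CH2Cl2 in the presence of 2-ethoxyethanol to 4β-(2-ethoxyethoxy)-5,7,3',4'-tetra-O-benzyl-(−)-epicatechin F2. F2 would then be ionised with Me3SiOTf in CH2Cl2 at −78 °C in the presence of excess 10, whose C8 should add trans to the 3-hydroxyl and give 14 directly.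

Step 5. The free carboxylic acid at 60 °C may ionise the mixed acetal (loss of the aryloxy group, then cyclisation of the liberated phenol onto the alkyne), and the Z selectivity may erode. The fallback avoids both the alkyne and any free acid, sets out from 6 and returns at 8. Stork–Zhao olefination of 6 with the ylide from (iodomethyl)triphenylphosphonium iodide and NaN(SiMe3)2 (THF, −78 °C) would give the (Z)-vinyl iodide 1,5-bis(benzyloxy)-3-{[3,4-bis(benzyloxy)phenyl](methoxy)methoxy}-2-[(Z)-2-iodoethenyl]benzene F3. A copper-catalysed Ullmann-type C–O coupling of F3 with CsOAc (CuI, 3,4,7,8-tetramethyl-1,10-phenanthroline, toluene, 80 °C) would then give 8 with retention of the alkene geometry.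

Step 3. The α-chloro ether and the mixed acetal may ionise or hydrolyse prematurely during alkylation, work-up or chromatography. The fallback builds the O1–C2 bond as a robust ether first and raises it to the acetal level oxidatively, sets out from 2 and returns at 6. Alkylation of 2 with commercial 3,4-bis(benzyloxy)benzyl chloride (K2CO3, KI cat., DMF) would give 2,4-bis(benzyloxy)-6-{[3,4-bis(benzyloxy)benzyl]oxy}benzaldehyde F4. Oxidative benzylic C–H cleavage of F4 with DDQ in anhydrous CH2Cl2/MeOH, with methanol trapping the oxocarbenium ion, would give 6.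

Further compounds
F1 | step 7 | 5,7,3',4'-tetra-O-benzyl-(−)-epicatechin | C1c2c(OCc3ccccc3)cc(OCc3ccccc3)cc2O[C@H](c2ccc(OCc3ccccc3)c(OCc3ccccc3)c2)[C@@H]1O
F2 | step 7 | 4β-(2-ethoxyethoxy)-5,7,3',4'-tetra-O-benzyl-(−)-epicatechin | CCOCCO[C@H]1c2c(OCc3ccccc3)cc(OCc3ccccc3)cc2O[C@H](c2ccc(OCc3ccccc3)c(OCc3ccccc3)c2)[C@@H]1O
F3 | step 5 | 1,5-bis(benzyloxy)-3-{[3,4-bis(benzyloxy)phenyl](methoxy)methoxy}-2-[(Z)-2-iodoethenyl]benzene | I/C=C\c1c(OC(OC)c2ccc(OCc3ccccc3)c(OCc3ccccc3)c2)cc(OCc2ccccc2)cc1OCc1ccccc1
F4 | step 3 | 2,4-bis(benzyloxy)-6-{[3,4-bis(benzyloxy)benzyl]oxy}benzaldehyde | O=Cc1c(OCc2ccc(OCc3ccccc3)c(OCc3ccccc3)c2)cc(OCc2ccccc2)cc1OCc1ccccc1
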